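**Plan**

1. Numbering: ring A is the ketone-bearing ring (C1' acyl, O2', C3', O4', C5'), ring B is the 4-hydroxyphenyl ring, and the pyran ring is numbered as a chromene (O1 = O4', C2, C3, C4, C4a = C5', O7 = O2', C8 = C3').
2. Retrosynthesis: the ring B phenol is unmasked last (MOM ether); the C8 prenyl group is returned to O7 as a 1,1-dimethylallyl ether (aromatic Claisen); the pyran ring is then cut at C4–C4a and C2–C3, releasing acetylene and a 2-aryloxy-2-methylpropanoic acid; the two aryl ether bonds and the Cα–Cβ bond of the chain (aldol) follow.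
3. Enabling feature: C2 is quaternary (gem-dimethyl, bound to O1) and maps onto a stabilized tertiary α-aryloxy radical stored as a carboxylic acid, C3=C4 is an unsubstituted ring-cis vinylene (acetylene itself), and C4a is an ortho C–H of the O1 aryl ether.
4. Forward: rings A and B are joined by Claisen–Schmidt condensation and hydrogenation, O4' and then O2' are alkylated, the pyran ring is closed by a decarboxylative radical (4+2) annulation with acetylene, and a Claisen shift moves the parked C5 unit from O7 to C8.
5. Stereochemistry: the target has no stereocenter; the C3=C4 bond is cis by ring constraint, and the E-enone of the chalcone is removed by hydrogenation.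

Key step: step 8

**Route**

Step 1
Reactants: 1 1-(2,4-dihydroxyphenyl)ethan-1-one; 2 4-(methoxymethoxy)benzaldehyde
Product: 3 (E)-1-(2,4-dihydroxyphenyl)-3-[4-(methoxymethoxy)phenyl]prop-2-en-1-one
Conditions: KOH (60% aq.), EtOH, rt, 48 h; then 1 M HCl to pH 5, 0 °C
Reagents that add atoms: none
Why: Claisen–Schmidt condensation (crossed aldol addition and E1cB dehydration) between the methyl ketone and the non-enolizable aldehyde should give the E-enone, the MOM acetal being stable to hydroxide.

Step 2
Reactants: 3 (E)-1-(2,4-dihydroxyphenyl)-3-[4-(methoxymethoxy)phenyl]prop-2-en-1-one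
Product: 4 1-(2,4-dihydroxyphenyl)-3-[4-(methoxymethoxy)phenyl]propan-1-one
Conditions: H2 (1 atm), 10% Pd/C, EtOAc, rt
Reagents that add atoms: none
Why: Heterogeneous catalytic hydrogenation should saturate the enone C=C bond chemoselectively over the hydrogen-bonded aryl ketone and the MOM ether, and it is placed here because no other alkene is yet present.

Step 3
Reactants: 4 1-(2,4-dihydroxyphenyl)-3-[4-(methoxymethoxy)phenyl]propan-1-one; 5 ethyl 2-bromo-2-methylpropanoate
Product: 6 ethyl 2-[3-hydroxy-4-[3-[4-(methoxymethoxy)phenyl]propanoyl]phenoxy]-2-methylpropanoate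
Conditions: K2CO3, DMF, 70 °C
Reagents that add atoms: none
Why: Williamson etherification (SN2 displacement at the α-bromo ester, as in fibrate syntheses) should occur only at O4', the more acidic phenol that is not tied up in the hydrogen bond to the ketone.

Step 4
Reactants: 7 2-methylbut-3-en-2-ol
Product: 8 methyl 2-methylbut-3-en-2-yl carbonate
Conditions: ClCO2Me, pyridine, DMAP (cat.), CH2Cl2, 0 °C → rt
Reagents that add atoms: methyl chloroformate, COC(=O)Cl
Why: Acylation of the tertiary alcohol by the chloroformate through the N-acylpyridinium ion (carbonate formation) should give the allyl donor needed in step 5.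

Step 5
Reactants: 6 ethyl 2-[3-hydroxy-4-[3-[4-(methoxymethoxy)phenyl]propanoyl]phenoxy]-2-methylpropanoate; 8 methyl 2-methylbut-3-en-2-yl carbonate
Product: 9 ethyl 2-[4-[3-[4-(methoxymethoxy)phenyl]propanoyl]-3-(2-methylbut-3-en-2-yloxy)phenoxy]-2-methylpropanoate
Conditions: Pd(PPh3)4 (5 mol%), THF, 0 °C → rt
Reagents that add atoms: none
Why: Tsuji–Trost O-allylation, in which zerovalent palladium ionizes the carbonate with loss of CO2, the methoxide set free deprotonates the chelated phenol, and the phenoxide attacks the more substituted terminus of the 1,1-dimethylallyl palladium cation under kinetic control, should give the tertiary ether that parks the future prenyl group on O2' and shields C3'.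

Step 6
Reactants: 9 ethyl 2-[4-[3-[4-(methoxymethoxy)phenyl]propanoyl]-3-(2-methylbut-3-en-2-yloxy)phenoxy]-2-methylpropanoate
Product: 10 2-[4-[3-[4-(methoxymethoxy)phenyl]propanoyl]-3-(2-methylbut-3-en-2-yloxy)phenoxy]-2-methylpropanoic acid
Conditions: LiOH·H2O, THF/MeOH/H2O, rt; then 1 M HCl to pH 4, 0 °C
Reagents that add atoms: lithium hydroxide, [Li+].[OH-]
Why: Saponification (BAc2) of the α-aryloxy ester should be fast, the tertiary allyl aryl ether and the MOM acetal are stable to base, and the brief cold acidification to pH 4 should spare both.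

Step 7
Reactants: 10 2-[4-[3-[4-(methoxymethoxy)phenyl]propanoyl]-3-(2-methylbut-3-en-2-yloxy)phenoxy]-2-methylpropanoic acid
Product: 11 1,3-dioxoisoindolin-2-yl 2-[4-[3-[4-(methoxymethoxy)phenyl]propanoyl]-3-(2-methylbut-3-en-2-yloxy)phenoxy]-2-methylpropanoate
Conditions: N-hydroxyphthalimide, DIC, DMAP (cat.), CH2Cl2, rt
Reagents that add atoms: N-hydroxyphthalimide, O=C1c2ccccc2C(=O)N1O
Why: Carbodiimide-mediated (Steglich-type) esterification should convert the hindered acid into the redox-active N-acyloxyphthalimide, a standard radical precursor for 2-aryloxy-2-methylpropanoic acids.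

Step 8
Reactants: 11 1,3-dioxoisoindolin-2-yl 2-[4-[3-[4-(methoxymethoxy)phenyl]propanoyl]-3-(2-methylbut-3-en-2-yloxy)phenoxy]-2-methylpropanoate; 12 acetylene
Product: 13 1-[2,2-dimethyl-7-(2-methylbut-3-en-2-yloxy)-2H-chromen-6-yl]-3-[4-(methoxymethoxy)phenyl]propan-1-one
Conditions: fac-Ir(ppy)3 (1 mol%), HC≡CH (1 atm, saturated solution), degassed DMSO, blue LEDs (450 nm), rt
Reagents that add atoms: none
Why: Proposed new method: single-electron reduction of 11 by photoexcited Ir(ppy)3 (tris(2-phenylpyridinato)iridium, trivalent iridium) should expel CO2 and phthalimide anion to give the tertiary α-aryloxy radical at the future C2, which adds to acetylene (new C2–C3 bond), after which the σ-vinyl radical at C4 attacks the ortho carbon of ring A (new C4–C4a bond) and the cyclohexadienyl radical is oxidized by the tetravalent iridium species and deprotonated by phthalimide anion, so that the process is redox-neutral. The closest known reaction types are the photoredox (4+2) radical annulation of N-acyloxyphthalimides of aryloxy acids with olefins to chromans, the radical cascades of aryl propargyl ethers that close 2H-chromenes through the same kind of vinyl radical, and photoredox radical additions to acetylene gas. The pyran ring closes by six-membered ortho attack of the vinyl radical on the arene (homolytic aromatic substitution), whereas the competing five-membered ipso attack is reversible and unproductive because its fragmentation would have to give an alkoxyl radical. No stereocenter is formed, and the cis geometry of C3=C4 follows from ring closure of the rapidly inverting vinyl radical. The step needs site selectivity for C5' (para to O2') over C3' (between the two oxygens), and the bulky 1,1-dimethylallyl ether on O2' is there to screen C3' and to remove the hydrogen-bond chelate that would otherwise fix the ring bonds in favor of C3'. It also needs the C2 radical to meet acetylene before any intramolecular trap, which is why no alkene sits ortho to O4' at this stage, the allyl group on O2' has no allylic hydrogen, and acetylene is kept at saturation.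

Step 9
Reactants: 13 1-[2,2-dimethyl-7-(2-methylbut-3-en-2-yloxy)-2H-chromen-6-yl]-3-[4-(methoxymethoxy)phenyl]propan-1-one
Product: 15 1-[7-hydroxy-2,2-dimethyl-8-(3-methylbut-2-en-1-yl)-2H-chromen-6-yl]-3-[4-(methoxymethoxy)phenyl]propan-1-one, via ortho-dienone 14 (not isolated)
Conditions: PhNEt2, 130 °C
Reagents that add atoms: none
Why: Aromatic Claisen rearrangement ([3,3]-sigmatropic shift) should transfer the 1,1-dimethylallyl group from O7 with allylic inversion to C8, the only free ortho position, and enolization of dienone 14 restores the phenol, which is then hydrogen-bonded to the ketone.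

Step 10
Reactants: 15 1-[7-hydroxy-2,2-dimethyl-8-(3-methylbut-2-en-1-yl)-2H-chromen-6-yl]-3-[4-(methoxymethoxy)phenyl]propan-1-one
Product: 16 1-[7-hydroxy-2,2-dimethyl-8-(3-methylbut-2-en-1-yl)-2H-chromen-6-yl]-3-(4-hydroxyphenyl)propan-1-one
Conditions: HCl (3 M aq.), MeOH, 40 °C
Reagents that add atoms: none
Why: Acid-catalysed acetal solvolysis should remove the phenolic MOM group under conditions mild enough (as used for prenylated chalcones) to leave the chelated ortho-prenyl phenol and the chromene untouched.

**Compound list**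

1 | 1-(2,4-dihydroxyphenyl)ethan-1-one | CC(=O)c1ccc(O)cc1O | starting material
2 | 4-(methoxymethoxy)benzaldehyde | COCOc1ccc(C=O)cc1 | starting material
3 | (E)-1-(2,4-dihydroxyphenyl)-3-[4-(methoxymethoxy)phenyl]prop-2-en-1-one | COCOc1ccc(/C=C/C(=O)c2ccc(O)cc2O)cc1 | intermediate
4 | 1-(2,4-dihydroxyphenyl)-3-[4-(methoxymethoxy)phenyl]propan-1-one | COCOc1ccc(CCC(=O)c2ccc(O)cc2O)cc1 | intermediate
5 | ethyl 2-bromo-2-methylpropanoate | CCOC(=O)C(C)(C)Br | starting material
6 | ethyl 2-[3-hydroxy-4-[3-[4-(methoxymethoxy)phenyl]propanoyl]phenoxy]-2-methylpropanoate | CCOC(=O)C(C)(C)Oc1ccc(C(=O)CCc2ccc(OCOC)cc2)c(O)c1 | intermediate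
7 | 2-methylbut-3-en-2-ol | C=CC(C)(C)O | starting material
8 | methyl 2-methylbut-3-en-2-yl carbonate | COC(=O)OC(C)(C)C=C | intermediate
9 | ethyl 2-[4-[3-[4-(methoxymethoxy)phenyl]propanoyl]-3-(2-methylbut-3-en-2-yloxy)phenoxy]-2-methylpropanoate | CCOC(=O)C(C)(C)Oc1ccc(C(=O)CCc2ccc(OCOC)cc2)c(OC(C)(C)C=C)c1 | intermediate
10 | 2-[4-[3-[4-(methoxymethoxy)phenyl]propanoyl]-3-(2-methylbut-3-en-2-yloxy)phenoxy]-2-methylpropanoic acid | OC(=O)C(C)(C)Oc1ccc(C(=O)CCc2ccc(OCOC)cc2)c(OC(C)(C)C=C)c1 | intermediate
11 | 1,3-dioxoisoindolin-2-yl 2-[4-[3-[4-(methoxymethoxy)phenyl]propanoyl]-3-(2-methylbut-3-en-2-yloxy)phenoxy]-2-methylpropanoate | O=C(ON1C(=O)c2ccccc2C1=O)C(C)(C)Oc1ccc(C(=O)CCc2ccc(OCOC)cc2)c(OC(C)(C)C=C)c1 | intermediate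
12 | acetylene (ethyne) | C#C | starting material
13 | 1-[2,2-dimethyl-7-(2-methylbut-3-en-2-yloxy)-2H-chromen-6-yl]-3-[4-(methoxymethoxy)phenyl]propan-1-one | COCOc1ccc(CCC(=O)c2cc3C=CC(C)(C)Oc3cc2OC(C)(C)C=C)cc1 | intermediate
14 | 6-[3-[4-(methoxymethoxy)phenyl]propanoyl]-2,2-dimethyl-8-(3-methylbut-2-en-1-yl)-2H-chromen-7(8H)-one (racemic at C8, stereocenter lost on enolization) | COCOc1ccc(CCC(=O)C2=CC3=C(OC(C)(C)C=C3)C(CC=C(C)C)C2=O)cc1 | intermediate (not isolated)
15 | 1-[7-hydroxy-2,2-dimethyl-8-(3-methylbut-2-en-1-yl)-2H-chromen-6-yl]-3-[4-(methoxymethoxy)phenyl]propan-1-one | COCOc1ccc(CCC(=O)c2cc3C=CC(C)(C)Oc3c(CC=C(C)C)c2O)cc1 | intermediate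
16 | 1-[7-hydroxy-2,2-dimethyl-8-(3-methylbut-2-en-1-yl)-2H-chromen-6-yl]-3-(4-hydroxyphenyl)propan-1-one | CC(C)=CCc1c(O)c(C(=O)CCc2ccc(O)cc2)cc2c1OC(C)(C)C=C2 | target

**Step count and risks**

Total steps: 10. Longest linear sequence: 9 (steps 1–3 and 5–10; step 4 prepares the allyl donor).

Step 8 (the step proposed as a new method). The tertiary radical may be oxidized, reduced or dimerize before the weakly activated acetylene captures it, or the vinyl radical may close at C3' instead of C5'. The fallback uses known chemistry, sets out from 4 and comes back to the route at 15. Compound 4 is C-prenylated between its two oxygens with prenyl bromide in aqueous KOH (nuclear alkylation of the phenoxide) to give 1-[2,4-dihydroxy-3-(3-methylbut-2-en-1-yl)phenyl]-3-[4-(methoxymethoxy)phenyl]propan-1-one F1. The free O4' of F1 is etherified with 3-chloro-3-methylbut-1-yne (K2CO3, KI, acetone, reflux) to give 1-[2-hydroxy-3-(3-methylbut-2-en-1-yl)-4-(2-methylbut-3-yn-2-yloxy)phenyl]-3-[4-(methoxymethoxy)phenyl]propan-1-one F2. Heating F2 in PhNEt2 at about 180 °C should bring about propargyl Claisen rearrangement to C5' (C3' being blocked by the prenyl group), 1,5-hydrogen shift and oxa-6π electrocyclization, giving 15.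

Step 5. The hydrogen-bonded phenoxide may be too weak a nucleophile for the allyl palladium cation, or the tertiary ether may isomerize to the linear prenyl ether. The fallback sets out from 6 and comes back at 9. Copper-catalysed propargylation of 6 with 3-chloro-3-methylbut-1-yne (DBU, CuCl2 cat., MeCN, 0 °C) gives ethyl 2-[4-[3-[4-(methoxymethoxy)phenyl]propanoyl]-3-(2-methylbut-3-yn-2-yloxy)phenoxy]-2-methylpropanoate F3. Semihydrogenation of F3 (H2, 1 atm, Pd/CaCO3 poisoned with Pb(OAc)2, quinoline, EtOAc) gives 9.

Step 9. The ether may lose its C5 unit by heterolysis or retro-ene elimination instead of undergoing the sigmatropic shift. The fallback sets out from 13 and comes back at 15. The allyl ether is cleaved on purpose with Pd(PPh3)4 and morpholine (THF, rt) to give 1-(7-hydroxy-2,2-dimethyl-2H-chromen-6-yl)-3-[4-(methoxymethoxy)phenyl]propan-1-one F4. The phenoxide of F4 is then C-prenylated at C8, its only free ortho position, with prenyl bromide in aqueous KOH to give 15.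

**Further compounds**

F1 | step 8 | 1-[2,4-dihydroxy-3-(3-methylbut-2-en-1-yl)phenyl]-3-[4-(methoxymethoxy)phenyl]propan-1-one | COCOc1ccc(CCC(=O)c2ccc(O)c(CC=C(C)C)c2O)cc1
F2 | step 8 | 1-[2-hydroxy-3-(3-methylbut-2-en-1-yl)-4-(2-methylbut-3-yn-2-yloxy)phenyl]-3-[4-(methoxymethoxy)phenyl]propan-1-one | COCOc1ccc(CCC(=O)c2ccc(OC(C)(C)C#C)c(CC=C(C)C)c2O)cc1
F3 | step 5 | ethyl 2-[4-[3-[4-(methoxymethoxy)phenyl]propanoyl]-3-(2-methylbut-3-yn-2-yloxy)phenoxy]-2-methylpropanoate | CCOC(=O)C(C)(C)Oc1ccc(C(=O)CCc2ccc(OCOC)cc2)c(OC(C)(C)C#C)c1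
F4 | step 9 | 1-(7-hydroxy-2,2-dimethyl-2H-chromen-6-yl)-3-[4-(methoxymethoxy)phenyl]propan-1-one | COCOc1ccc(CCC(=O)c2cc3C=CC(C)(C)Oc3cc2O)cc1
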